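- Midnight and dusk get the same initiator, 8.4 mM, but midnight holds more free monomer than dusk, 0.60 M against 0.20 M, so the question you face is how much monomer ends up in chains for each chain begun.

common to all: initiator 8.4 mM
- south: free monomer 0.23 M; run made earlier
- south-west: free monomer 0.78 M; run made earlier
- dusk: free monomer 0.20 M; time 1.0 h
- midnight: free monomer 0.60 M; time 1.0 h

| run | time / min | monomer in chains / % |
|---|---|---|
| south | 8.00 | 9.1 |
| south | 20.0 | 13.6 |
| south | 40.0 | 15.2 |
| south | 60.0 | 16.4 |
| south-west | 8.00 | 10.3 |
| south-west | 20.0 | 14.4 |
| south-west | 40.0 | 17.8 |
| south-west | 60.0 | 18.6 |

(scatter of a reading: 0.5 percentage points)

- the average divides the monomer in chains by the number of chains begun, living and dead together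
- the earlier runs do not show the number of chains; that part of a forecast is a guess

- which of the two ends with the longer chains by the average number of monomer units in a chain (chains begun, living or dead) ("neither" if they lie within 10 %) (dusk / midnight / neither)
- average number of monomer units in a chain (chains begun, living or dead) at the end, dusk
- average number of monomer units in a chain (chains begun, living or dead) at the end, midnight

- You could try to follow the clock, but the length, which is the number-average degree of polymerisation, is by its definition the ratio of two totals at the asked time, monomer in chains over chains begun, so you can estimate those two totals at that moment directly.
- For the first total you take the south reading at 60.0 min, which is the asked time, and for the second you guess one chain per initiator, so dusk gets 3.90, the units per initiator, meaning the fraction of free monomer in chains times c(free monomer) charged over c(initiator) charged, and midnight, with the south-west reading, gets 13.3.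
- You should object that dusk and midnight are not the earlier flasks, but the fraction moved from 16.4 % to 18.6 % while the charge grew 3.39 times, so the smaller shifts in charge here should move it little.
- The harder objection is that the runs do not show the chains, so the absolute lengths stay a guess; a factor common to both flasks, though, cancels in the ratio 3.41, which keeps midnight ahead.
- The forecast says midnight, with 4 for dusk and 13 for midnight, and adds that “The ratio is much firmer than the absolute values”; it draws on the same readings as your reckoning, so the closeness of the two is no check.

    free monomer + living end → monomer in chains + living end, rate k1*[living end]*[free monomer] (k = 0.0952 L mol⁻¹ s⁻¹)
    2 living end → dead end (k = 0.953 L mol⁻¹ s⁻¹)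
    free monomer + initiator → living end + monomer in chains (k = 0.0261 L mol⁻¹ s⁻¹)
    monomer in chains + living end → free monomer + living end, rate k4*[living end] as long as [monomer in chains] is above zero (k = 0.00875 s⁻¹)

- The flask gives 3.77 for dusk and 13.0 for midnight, so midnight ends with the longer chains. In dusk at 1.00 h, the initiator stands at 0 % of its charge and the monomer in chains at 15.8 %. Units per initiator gave 3.90 and 13.3, and their ratio of 3.41 lies well beyond the 10 % band, so the answer stands a long way from "neither".
- In the neighbour, midnight with 0.021 M of initiator, units per initiator with the south-west reading gives 5.31.
- The computed length there is 7.11, with 24.9 % of the free monomer in chains at 1.00 h against the 18.6 % read in the south-west run.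

Readings and results were generated by integration for substances that don't exist; the scatter is artificial.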